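**Assumption:** locants C1–C8a in the text are those of the isochromene skeleton of the target (C8 = ring ketone, C7 = carbinol carbon, C6 = carbon bearing the 2-oxononyl chain), and (E)-1-bromoprop-1-ene is bought as the pure E isomer.

## Retrosynthetic overview

1. The pyran ring is formed last: O–C3 bond by 6-endo cycloisomerisation of a 2-(hydroxymethyl)-3-(pent-3-en-1-ynyl)cyclohex-2-enone.
2. C4a=C8a comes from Saegusa dehydrogenation; the enyne from Sonogashira coupling of a terminal alkyne made from the isopropenyl group of carvone; C1 from a formaldehyde aldol at C8a.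
3. The C7–O bond comes from Rubottom oxidation of the regio-defined silyl enol ether that the key step delivers.
4. Key C6–CH2 bond: Mukaiyama–Michael addition of the silyl enol ether of nonan-2-one to (R)-carvone. The isopropenyl centre steers C6, C6 steers C7, and the isopropenyl centre is then erased. The carbocycle is the carvone ring throughout.

## Route

Step 1
Reactants: 1 nonan-2-one
Product: 2 triethyl(non-1-en-2-yloxy)silane
Conditions: LiN(iPr)2, THF, −78 °C; Et3SiCl, −78 °C to rt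
Reagents that add atoms: chlorotriethylsilane, CC[Si](Cl)(CC)CC
Why: Kinetic deprotonation of the methyl ketone by the hindered amide removes a CH3 proton and O-silylation traps the terminal enolate (kinetic silyl enol ether formation), with no stereocentre involved.

Step 2
Reactants: 3 (R)-carvone; 2 triethyl(non-1-en-2-yloxy)silane
Product: 4 1-[(1S,5R)-2-methyl-5-(prop-1-en-2-yl)-3-(triethylsilyloxy)cyclohex-2-en-1-yl]nonan-2-one
Conditions: Ph3CSbCl6 (5 mol %), CH2Cl2, −78 °C; pyridine quench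
Reagents that add atoms: none
Why: In this trityl-catalysed Mukaiyama–Michael addition the enol ether attacks the enone β-carbon axially on the face anti to the isopropenyl group, which sets C6 (S) trans to it, and silyl transfer leaves a regio-defined C8=C7 triethylsilyl enol ether.

Step 3
Reactants: 4 1-[(1S,5R)-2-methyl-5-(prop-1-en-2-yl)-3-(triethylsilyloxy)cyclohex-2-en-1-yl]nonan-2-one
Product: 6 (2S,3S,5R)-2-methyl-3-(2-oxononyl)-5-(prop-1-en-2-yl)-2-(triethylsilyloxy)cyclohexan-1-one, via silyloxy epoxide 5 (not isolated)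
Conditions: mCPBA (1.05 equiv), NaHCO3, CH2Cl2, −20 to 0 °C
Reagents that add atoms: 3-chloroperoxybenzoic acid, OOC(=O)c1cccc(Cl)c1
Why: In this Rubottom oxidation the electron-rich tetrasubstituted enol ether is epoxidised much faster than the 1,1-disubstituted alkene and from the face anti to the adjacent pseudoaxial C6 chain, and silyl migration opens the epoxide to the α-silyloxy ketone, setting C7 (S) with oxygen trans to the chain.

Step 4
Reactants: 6 (2S,3S,5R)-2-methyl-3-(2-oxononyl)-5-(prop-1-en-2-yl)-2-(triethylsilyloxy)cyclohexan-1-one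
Product: 7 (2S,3S,5R)-3-[(2-heptyl-1,3-dioxolan-2-yl)methyl]-2-methyl-5-(prop-1-en-2-yl)-2-(triethylsilyloxy)cyclohexan-1-one
Conditions: (Me3SiOCH2)2 (1.2 equiv), Me3SiOTf (5 mol %), CH2Cl2, −78 to −20 °C; pyridine
Reagents that add atoms: 1,2-bis(trimethylsilyloxy)ethane, C[Si](C)(C)OCCO[Si](C)(C)C
Why: Noyori ketalisation under kinetic control takes the unhindered side-chain ketone and leaves the ring ketone, which is shielded by the silyloxy-bearing quaternary carbon, and no stereocentre is touched.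

Step 5
Reactants: 7 (2S,3S,5R)-3-[(2-heptyl-1,3-dioxolan-2-yl)methyl]-2-methyl-5-(prop-1-en-2-yl)-2-(triethylsilyloxy)cyclohexan-1-one
Product: 8 (2S,3S,5R,6R)-3-[(2-heptyl-1,3-dioxolan-2-yl)methyl]-6-(hydroxymethyl)-2-methyl-5-(prop-1-en-2-yl)-2-(triethylsilyloxy)cyclohexan-1-one
Conditions: LiN(iPr)2, THF, −78 °C; CH2O (g, from cracked paraformaldehyde), −78 °C; AcOH
Reagents that add atoms: formaldehyde, C=O
Why: The ring ketone can be deprotonated only at C8a because C7 is quaternary, and crossed aldol addition to monomeric formaldehyde occurs anti to the neighbouring isopropenyl group, giving a C8a centre that is later made planar so its ratio does not matter.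

Step 6
Reactants: 8 (2S,3S,5R,6R)-3-[(2-heptyl-1,3-dioxolan-2-yl)methyl]-6-(hydroxymethyl)-2-methyl-5-(prop-1-en-2-yl)-2-(triethylsilyloxy)cyclohexan-1-one
Product: 9 (2S,3S,5R,6R)-6-[(tert-butyldimethylsilyloxy)methyl]-3-[(2-heptyl-1,3-dioxolan-2-yl)methyl]-2-methyl-5-(prop-1-en-2-yl)-2-(triethylsilyloxy)cyclohexan-1-one
Conditions: tBuMe2SiCl, imidazole, DMF, 0 °C to rt
Reagents that add atoms: tert-butyldimethylsilyl chloride, CC(C)(C)[Si](C)(C)Cl
Why: Imidazole-promoted silylation of the primary alcohol blocks retro-aldol loss of formaldehyde and leaves the hindered ketone untouched.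

Step 7
Reactants: 9 (2S,3S,5R,6R)-6-[(tert-butyldimethylsilyloxy)methyl]-3-[(2-heptyl-1,3-dioxolan-2-yl)methyl]-2-methyl-5-(prop-1-en-2-yl)-2-(triethylsilyloxy)cyclohexan-1-one
Product: 11 (2S,3S,5R,6R)-5-acetyl-6-[(tert-butyldimethylsilyloxy)methyl]-3-[(2-heptyl-1,3-dioxolan-2-yl)methyl]-2-methyl-2-(triethylsilyloxy)cyclohexan-1-one, via secondary ozonide 10 (not isolated)
Conditions: O3, CH2Cl2, −78 °C; PPh3, −78 °C to rt
Reagents that add atoms: ozone, [O-][O+]=O
Why: In this ozonolysis the isopropenyl group is the only C=C bond and the ketal carbon carries no C–H bond for ozone to attack, so reductive work-up gives the methyl ketone with C4a unchanged.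

Step 8
Reactants: 11 (2S,3S,5R,6R)-5-acetyl-6-[(tert-butyldimethylsilyloxy)methyl]-3-[(2-heptyl-1,3-dioxolan-2-yl)methyl]-2-methyl-2-(triethylsilyloxy)cyclohexan-1-one
Product: 13 (2S,3S,5R,6R)-6-[(tert-butyldimethylsilyloxy)methyl]-5-ethynyl-3-[(2-heptyl-1,3-dioxolan-2-yl)methyl]-2-methyl-2-(triethylsilyloxy)cyclohexan-1-one, via enol triflate 12 (not isolated)
Conditions: KN(SiMe3)2 (1.05 equiv), THF, −78 °C; PhNTf2 (1.0 equiv); then LiN(iPr)2 (2.5 equiv), −78 °C; AcOH
Reagents that add atoms: none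
Why: Kinetic deprotonation takes the CH3 of the methyl ketone (the only competing acidic C–H is the hindered tertiary one at C8a), O-triflation follows, and amide-induced anti-elimination of triflic acid from the 1-alkenyl triflate at −78 °C gives the terminal alkyne (ketone-to-alkyne conversion via an enol triflate).

Step 9
Reactants: 13 (2S,3S,5R,6R)-6-[(tert-butyldimethylsilyloxy)methyl]-5-ethynyl-3-[(2-heptyl-1,3-dioxolan-2-yl)methyl]-2-methyl-2-(triethylsilyloxy)cyclohexan-1-one; 14 (E)-1-bromoprop-1-ene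
Product: 15 (2S,3S,5R,6R)-6-[(tert-butyldimethylsilyloxy)methyl]-3-[(2-heptyl-1,3-dioxolan-2-yl)methyl]-2-methyl-5-[(3E)-pent-3-en-1-yn-1-yl]-2-(triethylsilyloxy)cyclohexan-1-one
Conditions: Pd(PPh3)4 (5 mol %), CuI (10 mol %), Et2NH, THF, rt
Reagents that add atoms: none
Why: In this Sonogashira coupling, oxidative addition of zerovalent palladium to the vinyl bromide and the final reductive elimination both go with retention, so the E geometry passes into the enyne.

Step 10
Reactants: 15 (2S,3S,5R,6R)-6-[(tert-butyldimethylsilyloxy)methyl]-3-[(2-heptyl-1,3-dioxolan-2-yl)methyl]-2-methyl-5-[(3E)-pent-3-en-1-yn-1-yl]-2-(triethylsilyloxy)cyclohexan-1-one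
Product: 17 (5S,6S)-2-[(tert-butyldimethylsilyloxy)methyl]-5-[(2-heptyl-1,3-dioxolan-2-yl)methyl]-6-methyl-3-[(3E)-pent-3-en-1-yn-1-yl]-6-(triethylsilyloxy)cyclohex-2-en-1-one, via trimethylsilyl enol ether 16 (not isolated)
Conditions: LiN(iPr)2, Me3SiCl (internal quench), THF, −78 °C; then Pd(OAc)2 (1.2 equiv), MeCN, rt
Reagents that add atoms: none
Why: In this Saegusa–Ito oxidation the only possible enol silane (C8=C8a) is palladated at C8a and β-hydride elimination takes the propargylic C4a–H, giving the tetrasubstituted enone conjugated with the alkyne and erasing the C4a and C8a centres.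

Step 11
Reactants: 17 (5S,6S)-2-[(tert-butyldimethylsilyloxy)methyl]-5-[(2-heptyl-1,3-dioxolan-2-yl)methyl]-6-methyl-3-[(3E)-pent-3-en-1-yn-1-yl]-6-(triethylsilyloxy)cyclohex-2-en-1-one
Product: 18 (5S,6S)-6-hydroxy-2-(hydroxymethyl)-6-methyl-5-(2-oxononyl)-3-[(3E)-pent-3-en-1-yn-1-yl]cyclohex-2-en-1-one
Conditions: 2 M HCl (aq), THF, rt
Reagents that add atoms: water, O
Why: Mild aqueous acid hydrolyses both silyl ethers and the dioxolane in one global deprotection, while C6 and C7 are untouched because C7 is quaternary and C6 is not enolisable.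

Step 12
Reactants: 18 (5S,6S)-6-hydroxy-2-(hydroxymethyl)-6-methyl-5-(2-oxononyl)-3-[(3E)-pent-3-en-1-yn-1-yl]cyclohex-2-en-1-one
Product: 19 (6S,7S)-7-hydroxy-7-methyl-6-(2-oxononyl)-3-[(1E)-prop-1-en-1-yl]-1,5,6,7-tetrahydro-8H-isochromen-8-one
Conditions: Ph3PAuCl (5 mol %), AgOSO2CF3 (5 mol %), CH2Cl2, rt
Reagents that add atoms: none
Why: In this gold-catalysed 6-endo-dig hydroalkoxylation the hydroxymethyl oxygen attacks the activated alkyne at the carbon remote from the electron-poor enone and stabilised by the propenyl group, and protodeauration gives the 1H-isochromene dienol ether without touching C6 or C7.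

## Compound list

1 | nonan-2-one | CCCCCCCC(C)=O | starting material
2 | triethyl(non-1-en-2-yloxy)silane | C=C(CCCCCCC)O[Si](CC)(CC)CC | intermediate
3 | (R)-carvone, (5R)-2-methyl-5-(prop-1-en-2-yl)cyclohex-2-en-1-one | O=C1C(C)=CC[C@@H](C(C)=C)C1 | starting material
4 | 1-[(1S,5R)-2-methyl-5-(prop-1-en-2-yl)-3-(triethylsilyloxy)cyclohex-2-en-1-yl]nonan-2-one | CC[Si](CC)(CC)OC1=C(C)[C@H](CC(=O)CCCCCCC)C[C@@H](C(C)=C)C1 | intermediate
5 | silyloxy epoxide of 4 (C7–C8 epoxide, oxygen anti to the 2-oxononyl chain) | CC[Si](CC)(CC)O[C@]12O[C@@]1(C)[C@H](CC(=O)CCCCCCC)C[C@@H](C(C)=C)C2 | intermediate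
6 | (2S,3S,5R)-2-methyl-3-(2-oxononyl)-5-(prop-1-en-2-yl)-2-(triethylsilyloxy)cyclohexan-1-one | O=C1[C@@](C)(O[Si](CC)(CC)CC)[C@H](CC(=O)CCCCCCC)C[C@@H](C(C)=C)C1 | intermediate
7 | (2S,3S,5R)-3-[(2-heptyl-1,3-dioxolan-2-yl)methyl]-2-methyl-5-(prop-1-en-2-yl)-2-(triethylsilyloxy)cyclohexan-1-one | O=C1[C@@](C)(O[Si](CC)(CC)CC)[C@H](CC2(CCCCCCC)OCCO2)C[C@@H](C(C)=C)C1 | intermediate
8 | (2S,3S,5R,6R)-3-[(2-heptyl-1,3-dioxolan-2-yl)methyl]-6-(hydroxymethyl)-2-methyl-5-(prop-1-en-2-yl)-2-(triethylsilyloxy)cyclohexan-1-one | O=C1[C@@](C)(O[Si](CC)(CC)CC)[C@H](CC2(CCCCCCC)OCCO2)C[C@@H](C(C)=C)[C@@H]1CO | intermediate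
9 | (2S,3S,5R,6R)-6-[(tert-butyldimethylsilyloxy)methyl]-3-[(2-heptyl-1,3-dioxolan-2-yl)methyl]-2-methyl-5-(prop-1-en-2-yl)-2-(triethylsilyloxy)cyclohexan-1-one | O=C1[C@@](C)(O[Si](CC)(CC)CC)[C@H](CC2(CCCCCCC)OCCO2)C[C@@H](C(C)=C)[C@@H]1CO[Si](C)(C)C(C)(C)C | intermediate
10 | secondary ozonide of 9 (3-methyl-1,2,4-trioxolan-3-yl in place of isopropenyl; mixture at the ozonide carbon) | O=C1[C@@](C)(O[Si](CC)(CC)CC)[C@H](CC2(CCCCCCC)OCCO2)C[C@@H](C3(C)OOCO3)[C@@H]1CO[Si](C)(C)C(C)(C)C | intermediate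
11 | (2S,3S,5R,6R)-5-acetyl-6-[(tert-butyldimethylsilyloxy)methyl]-3-[(2-heptyl-1,3-dioxolan-2-yl)methyl]-2-methyl-2-(triethylsilyloxy)cyclohexan-1-one | O=C1[C@@](C)(O[Si](CC)(CC)CC)[C@H](CC2(CCCCCCC)OCCO2)C[C@@H](C(C)=O)[C@@H]1CO[Si](C)(C)C(C)(C)C | intermediate
12 | kinetic enol triflate of 11 (1-(trifluoromethanesulfonyloxy)ethenyl in place of acetyl) | O=C1[C@@](C)(O[Si](CC)(CC)CC)[C@H](CC2(CCCCCCC)OCCO2)C[C@@H](C(=C)OS(=O)(=O)C(F)(F)F)[C@@H]1CO[Si](C)(C)C(C)(C)C | intermediate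
13 | (2S,3S,5R,6R)-6-[(tert-butyldimethylsilyloxy)methyl]-5-ethynyl-3-[(2-heptyl-1,3-dioxolan-2-yl)methyl]-2-methyl-2-(triethylsilyloxy)cyclohexan-1-one | O=C1[C@@](C)(O[Si](CC)(CC)CC)[C@H](CC2(CCCCCCC)OCCO2)C[C@@H](C#C)[C@@H]1CO[Si](C)(C)C(C)(C)C | intermediate
14 | (E)-1-bromoprop-1-ene | C/C=C/Br | starting material
15 | (2S,3S,5R,6R)-6-[(tert-butyldimethylsilyloxy)methyl]-3-[(2-heptyl-1,3-dioxolan-2-yl)methyl]-2-methyl-5-[(3E)-pent-3-en-1-yn-1-yl]-2-(triethylsilyloxy)cyclohexan-1-one | O=C1[C@@](C)(O[Si](CC)(CC)CC)[C@H](CC2(CCCCCCC)OCCO2)C[C@@H](C#C/C=C/C)[C@@H]1CO[Si](C)(C)C(C)(C)C | intermediate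
16 | trimethylsilyl enol ether of 15 (C8=C8a) | C[Si](C)(C)OC=1[C@@](C)(O[Si](CC)(CC)CC)[C@H](CC2(CCCCCCC)OCCO2)C[C@@H](C#C/C=C/C)C1CO[Si](C)(C)C(C)(C)C | intermediate
17 | (5S,6S)-2-[(tert-butyldimethylsilyloxy)methyl]-5-[(2-heptyl-1,3-dioxolan-2-yl)methyl]-6-methyl-3-[(3E)-pent-3-en-1-yn-1-yl]-6-(triethylsilyloxy)cyclohex-2-en-1-one | O=C1[C@@](C)(O[Si](CC)(CC)CC)[C@H](CC2(CCCCCCC)OCCO2)CC(C#C/C=C/C)=C1CO[Si](C)(C)C(C)(C)C | intermediate
18 | (5S,6S)-6-hydroxy-2-(hydroxymethyl)-6-methyl-5-(2-oxononyl)-3-[(3E)-pent-3-en-1-yn-1-yl]cyclohex-2-en-1-one | O=C1[C@@](C)(O)[C@H](CC(=O)CCCCCCC)CC(C#C/C=C/C)=C1CO | intermediate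
19 | (6S,7S)-7-hydroxy-7-methyl-6-(2-oxononyl)-3-[(1E)-prop-1-en-1-yl]-1,5,6,7-tetrahydro-8H-isochromen-8-one | C/C=C/C1=CC2=C(CO1)C(=O)[C@@](C)(O)[C@H](CC(=O)CCCCCCC)C2 | target

## Step count and risks

Total: 12 steps. Longest linear sequence: 12 steps (nonan-2-one through steps 1–12), or 11 steps counted from carvone.

The three steps most likely to fail, each with a fallback:

**Step 2.** The silyl-transfer Michael addition of a ketone-derived enol ether to the α-methyl enone may be slow. The fallback sets out from 3 and comes back at 6. S-Ethyl thioacetate is converted (LiN(iPr)2, Et3SiCl) into the much more nucleophilic 1-(ethylsulfanyl)-1-(triethylsilyloxy)ethene F1. Its Mukaiyama–Michael addition to 3 under the same trityl catalysis gives the thioester silyl enol ether F2. Rubottom oxidation as in step 3 gives the α-silyloxy keto thioester F3. Fukuyama coupling of F3 with C7H15ZnI (PdCl2(PPh3)2 cat., toluene/THF, rt) builds the heptyl ketone without touching the ring ketone and delivers 6.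

**Step 8.** The ring ketone may be deprotonated at C8a in competition with the methyl ketone, with triflation there or loss of silanolate. The fallback sets out from 9 and comes back at 13, and takes the ring carbonyl out of play. NaBH4 in MeOH reduces 9 to the C8 carbinol F4, which is capped (Me3SiCl, imidazole) as the trimethylsilyl ether F5. Ozonolysis as in step 7 gives the methyl ketone F6, now the only carbonyl group. The same triflation–elimination gives the terminal alkyne F7. Citric acid in MeOH removes only the trimethylsilyl group to give the alkynyl carbinol F8, and Dess–Martin periodinane returns 13. The C8 configuration drawn is the expected major one and is immaterial, since it is oxidised away.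

**Step 10.** The Saegusa oxidation has to form a tetrasubstituted enone beside an enyne that can bind palladium. The fallback sets out from 15 and comes back at 17 by selenoxide elimination. Deprotonation with LiN(iPr)2 at −78 °C and PhSeBr, which enters anti to the enynyl group, gives the α-phenylselanyl ketone F9. H2O2 and pyridine in CH2Cl2 at 0 °C give the selenoxide F10, which undergoes syn-elimination with the cis C4a–H (away from the oxygen-bearing CH2) to give 17.

## Further compounds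

F1 | step 2 | 1-(ethylsulfanyl)-1-(triethylsilyloxy)ethene | C=C(SCC)O[Si](CC)(CC)CC
F2 | step 2 | S-ethyl 2-[(1S,5R)-2-methyl-5-(prop-1-en-2-yl)-3-(triethylsilyloxy)cyclohex-2-en-1-yl]ethanethioate | CC[Si](CC)(CC)OC1=C(C)[C@H](CC(=O)SCC)C[C@@H](C(C)=C)C1
F3 | step 2 | S-ethyl 2-[(1S,2S,5R)-2-methyl-3-oxo-5-(prop-1-en-2-yl)-2-(triethylsilyloxy)cyclohexyl]ethanethioate | O=C1[C@@](C)(O[Si](CC)(CC)CC)[C@H](CC(=O)SCC)C[C@@H](C(C)=C)C1
F4 | step 8 | C8 carbinol of 9 (ring ketone reduced, hydroxyl cis to the C6 chain) | O[C@@H]1[C@@](C)(O[Si](CC)(CC)CC)[C@H](CC2(CCCCCCC)OCCO2)C[C@@H](C(C)=C)[C@@H]1CO[Si](C)(C)C(C)(C)C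
F5 | step 8 | trimethylsilyl ether of F4 | C[Si](C)(C)O[C@@H]1[C@@](C)(O[Si](CC)(CC)CC)[C@H](CC2(CCCCCCC)OCCO2)C[C@@H](C(C)=C)[C@@H]1CO[Si](C)(C)C(C)(C)C
F6 | step 8 | methyl ketone from F5 (acetyl in place of isopropenyl) | C[Si](C)(C)O[C@@H]1[C@@](C)(O[Si](CC)(CC)CC)[C@H](CC2(CCCCCCC)OCCO2)C[C@@H](C(C)=O)[C@@H]1CO[Si](C)(C)C(C)(C)C
F7 | step 8 | terminal alkyne from F6 (ethynyl in place of acetyl) | C[Si](C)(C)O[C@@H]1[C@@](C)(O[Si](CC)(CC)CC)[C@H](CC2(CCCCCCC)OCCO2)C[C@@H](C#C)[C@@H]1CO[Si](C)(C)C(C)(C)C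
F8 | step 8 | C8 carbinol of 13 (F7 without the trimethylsilyl group) | O[C@@H]1[C@@](C)(O[Si](CC)(CC)CC)[C@H](CC2(CCCCCCC)OCCO2)C[C@@H](C#C)[C@@H]1CO[Si](C)(C)C(C)(C)C
F9 | step 10 | C8a-phenylselanyl derivative of 15 (selenium trans to the enynyl group) | O=C1[C@@](C)(O[Si](CC)(CC)CC)[C@H](CC2(CCCCCCC)OCCO2)C[C@@H](C#C/C=C/C)[C@]1(CO[Si](C)(C)C(C)(C)C)[Se]c3ccccc3
F10 | step 10 | selenoxide of F9 | O=C1[C@@](C)(O[Si](CC)(CC)CC)[C@H](CC2(CCCCCCC)OCCO2)C[C@@H](C#C/C=C/C)[C@]1(CO[Si](C)(C)C(C)(C)C)[Se](=O)c3ccccc3
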